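**Assumption:** natural (S)-(–)-liquiritigenin is bought as the single enantiomer (ee checked by chiral HPLC), and tert-butyl 2-methylbut-3-en-2-yl carbonate is bought (otherwise one step from 2-methylbut-3-en-2-ol and Boc2O). The target is the (2S)-flavan, the same spatial arrangement as C2 of (S)-liquiritigenin.

## Retrosynthetic overview

1. Kazinol B ⇒ 7-O-TIPS ether 14 ⇒ aromatic Claisen [3,3] of the 3′-O-(1,1-dimethylallyl) ether 13, which makes the C2′–prenyl bond.
2. 13 ⇒ phenol 11 ⇒ aryl bromide 9 (Br→OH); the pyran ring of 9 ⇒ aryl 1,1-dimethylpropargyl ether 8 by propargyl Claisen / 1,5-H shift / oxa-6π electrocyclization.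
3. 8 ⇒ ortho-bromophenol 6 ⇒ (S)-4′-hydroxyflavan 4 ⇒ (S)-liquiritigenin 1 (C2 purchased; C4=O removed; 7-OH masked as TIPS).
4. Ring order: the chroman (A/C) and B rings come intact from 1; the only ring built is the 2H-pyran (step 5).

## Route

**Step 1**
Reactants: 1, (S)-liquiritigenin; 2, chlorotriisopropylsilane
Product: 3, (2S)-2-(4-hydroxyphenyl)-7-(triisopropylsilyloxy)chroman-4-one
Conditions: TIPSCl (1.05 equiv), imidazole (2 equiv), DMF, –10 → 0 °C
Reagents that add atoms: chlorotriisopropylsilane, CC(C)[Si](Cl)(C(C)C)C(C)C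
Why: Chemoselective O-silylation; the 7-OH (vinylogous acid, pKa about 7.5) is ionised by imidazole and silylated ahead of the 4′-OH (pKa about 10), and the cold, weakly basic conditions avoid retro-oxa-Michael racemisation at C2.

**Step 2**
Reactants: 3
Product: 4, 4-[(2S)-7-(triisopropylsilyloxy)chroman-2-yl]phenol
Conditions: H2 (4 bar), 10% Pd/C, AcOH, 40 °C
Reagents that add atoms: none
Why: Catalytic hydrogenation and benzylic hydrogenolysis of the aryl ketone (via the flavan-4-ol), assisted by the para-silyloxy and ortho-alkoxy donors as in isoflavone → isoflavan reductions; C2 is not involved and stays S.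

**Step 3**
Reactants: 4; 5, N-bromosuccinimide
Product: 6, 2-bromo-4-[(2S)-7-(triisopropylsilyloxy)chroman-2-yl]phenol
Conditions: NBS (1.0 equiv), i-Pr2NH (10 mol%), CH2Cl2, –20 → 0 °C, dark
Reagents that add atoms: N-bromosuccinimide, O=C1CCC(=O)N1Br
Why: Amine-mediated ortho-selective electrophilic bromination of the free phenol (para position blocked; both activated A-ring positions are flanked by the bulky OTIPS); the bromine marks the future 3′-oxygen and blocks one ortho site.

**Step 4**
Reactants: 6; 7, 3-chloro-3-methylbut-1-yne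
Product: 8, (2S)-2-[3-bromo-4-(2-methylbut-3-yn-2-yloxy)phenyl]-7-(triisopropylsilyloxy)chroman
Conditions: 7 (1.5 equiv), DBU (1.6 equiv), CuCl2·2H2O (1 mol%), MeCN, 0 °C
Reagents that add atoms: 3-chloro-3-methylbut-1-yne, C#CC(C)(C)Cl
Why: Copper-catalysed propargylic etherification of the phenoxide; run cold so the 4′-phenoxide cannot open the chroman through a p-quinone methide, and after this step the 4′-oxygen is capped so that pathway is closed.

**Step 5**
Reactants: 8
Product: 9, (2S)-2-(8-bromo-2,2-dimethyl-2H-chromen-6-yl)-7-(triisopropylsilyloxy)chroman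
Conditions: o-xylene, 140 °C, Ar, 3 h
Reagents that add atoms: none
Why: Aryl propargyl Claisen rearrangement ([3,3]) to the only free ortho carbon, then 1,5-H shift to the o-quinone methide and oxa-6π electrocyclization closes the 2,2-dimethyl-2H-pyran; neutral thermal conditions leave C2 untouched.

**Step 6**
Reactants: 9; 10, hydrogen peroxide
Product: 11, 2,2-dimethyl-6-[(2S)-7-(triisopropylsilyloxy)chroman-2-yl]-2H-chromen-8-ol
Conditions: n-BuLi (1.1 equiv), THF, –78 °C; B(OMe)3, –78 → 0 °C; then 30% H2O2, aq NaOH, 0 °C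
Reagents that add atoms: hydrogen peroxide, OO
Why: Br/Li exchange, borylation and boronate oxidation (1,2-aryl shift to oxygen) convert C–Br into C–OH; the chromene alkene and aryl TIPS ether tolerate this, and with no para-OH on the B ring C2 is safe in base.

**Step 7**
Reactants: 11; 12, tert-butyl 2-methylbut-3-en-2-yl carbonate
Product: 13, (2S)-2-[2,2-dimethyl-8-(2-methylbut-3-en-2-yloxy)-2H-chromen-6-yl]-7-(triisopropylsilyloxy)chroman
Conditions: 12 (1.5 equiv), Pd(PPh3)4 (2 mol%), THF, 0 °C, 30 min
Reagents that add atoms: tert-butyl 2-methylbut-3-en-2-yl carbonate, C=CC(C)(C)OC(=O)OC(C)(C)C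
Why: Pd(0)-catalysed decarboxylative allylic etherification (Tsuji–Trost type); the phenoxide attacks the more substituted terminus of the 1,1-dimethyl-π-allyl complex, giving the tertiary ether as the kinetic product at low temperature.

**Step 8**
Reactants: 13
Product: 14, 2,2-dimethyl-7-(3-methylbut-2-en-1-yl)-6-[(2S)-7-(triisopropylsilyloxy)chroman-2-yl]-2H-chromen-8-ol
Conditions: PhMe, 110 °C, sealed tube, Ar, 3 h
Reagents that add atoms: none
Why: Aromatic Claisen rearrangement ([3,3]) to C2′, the only H-bearing ortho position (the other ortho carbon carries the pyran oxygen); allyl inversion delivers the linear prenyl group and frees the 3′-OH.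

**Step 9**
Reactants: 14
Product: 15, Kazinol B
Conditions: TBAF (1.1 equiv), AcOH (1.1 equiv), THF, 0 °C
Reagents that add atoms: none
Why: Fluoride desilylation of the aryl TIPS ether; buffering keeps the ortho-prenyl phenol and chromene intact, and the untouched C2 remains S.

## Compound list

1 | (S)-liquiritigenin, (2S)-7-hydroxy-2-(4-hydroxyphenyl)chroman-4-one | Oc1ccc([C@@H]2CC(=O)c3ccc(O)cc3O2)cc1 | starting material
2 | chlorotriisopropylsilane | CC(C)[Si](Cl)(C(C)C)C(C)C | starting material
3 | (2S)-2-(4-hydroxyphenyl)-7-(triisopropylsilyloxy)chroman-4-one | Oc1ccc([C@@H]2CC(=O)c3ccc(O[Si](C(C)C)(C(C)C)C(C)C)cc3O2)cc1 | intermediate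
4 | 4-[(2S)-7-(triisopropylsilyloxy)chroman-2-yl]phenol | Oc1ccc([C@@H]2CCc3ccc(O[Si](C(C)C)(C(C)C)C(C)C)cc3O2)cc1 | intermediate
5 | N-bromosuccinimide | O=C1CCC(=O)N1Br | starting material
6 | 2-bromo-4-[(2S)-7-(triisopropylsilyloxy)chroman-2-yl]phenol | Oc1ccc([C@@H]2CCc3ccc(O[Si](C(C)C)(C(C)C)C(C)C)cc3O2)cc1Br | intermediate
7 | 3-chloro-3-methylbut-1-yne | C#CC(C)(C)Cl | starting material
8 | (2S)-2-[3-bromo-4-(2-methylbut-3-yn-2-yloxy)phenyl]-7-(triisopropylsilyloxy)chroman | C#CC(C)(C)Oc1ccc([C@@H]2CCc3ccc(O[Si](C(C)C)(C(C)C)C(C)C)cc3O2)cc1Br | intermediate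
9 | (2S)-2-(8-bromo-2,2-dimethyl-2H-chromen-6-yl)-7-(triisopropylsilyloxy)chroman | CC1(C)C=Cc2cc([C@@H]3CCc4ccc(O[Si](C(C)C)(C(C)C)C(C)C)cc4O3)cc(Br)c2O1 | intermediate
10 | hydrogen peroxide | OO | starting material
11 | 2,2-dimethyl-6-[(2S)-7-(triisopropylsilyloxy)chroman-2-yl]-2H-chromen-8-ol | CC1(C)C=Cc2cc([C@@H]3CCc4ccc(O[Si](C(C)C)(C(C)C)C(C)C)cc4O3)cc(O)c2O1 | intermediate
12 | tert-butyl 2-methylbut-3-en-2-yl carbonate | C=CC(C)(C)OC(=O)OC(C)(C)C | starting material
13 | (2S)-2-[2,2-dimethyl-8-(2-methylbut-3-en-2-yloxy)-2H-chromen-6-yl]-7-(triisopropylsilyloxy)chroman | C=CC(C)(C)Oc1cc([C@@H]2CCc3ccc(O[Si](C(C)C)(C(C)C)C(C)C)cc3O2)cc2c1OC(C)(C)C=C2 | intermediate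
14 | 2,2-dimethyl-7-(3-methylbut-2-en-1-yl)-6-[(2S)-7-(triisopropylsilyloxy)chroman-2-yl]-2H-chromen-8-ol (7-O-TIPS-kazinol B) | CC(C)=CCc1c([C@@H]2CCc3ccc(O[Si](C(C)C)(C(C)C)C(C)C)cc3O2)cc2c(c1O)OC(C)(C)C=C2 | intermediate
15 | Kazinol B, 6-[(2S)-7-hydroxychroman-2-yl]-2,2-dimethyl-7-(3-methylbut-2-en-1-yl)-2H-chromen-8-ol | CC(C)=CCc1c([C@@H]2CCc3ccc(O)cc3O2)cc2c(c1O)OC(C)(C)C=C2 | target

## Summary

Total steps: 9. Longest linear sequence: 9 (fully linear from 1). Steps 7–9 can be telescoped without purifying 13, but are counted separately.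

Steps most likely to fail, each with a fallback that changes the approach:

1. **Step 2** (over-hydrogenolysis of the benzylic C2–O1 bond to a 1,3-diarylpropane, or stalling at the flavan-4-ol). Fallback: replace catalytic hydrogenation with a hydride/ionic sequence, NaBH4 reduction to the flavan-4-ol followed by Et3SiH/BF3·OEt2 deoxygenation at –40 °C.
2. **Step 3** (competing A-ring bromination or dibromination). Fallback: use a formyl group instead of bromine as the oxygen surrogate. Ortho-formylate 4 (MgCl2, Et3N, paraformaldehyde), form the propargyl ether, then Baeyer–Villiger/Dakin oxidation (mCPBA; NaHCO3/MeOH) to the 3′-OH before the thermal chromene formation. This replaces steps 3 and 6, but the hot basic formylation needs an ee check.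
3. **Step 8** (Claisen into the hindered C2′ may be accompanied by para migration to C6′ via the ipso-dienone/Cope pathway, or by cyclisation of the product to a chroman). Fallback: directed ortho-metalation instead of rearrangement. Convert 11 to its O-diethylcarbamate, lithiate at C2′ (s-BuLi/TMEDA, –78 °C), transmetalate to copper, alkylate with prenyl bromide, then remove the carbamate.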